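The route rests on cutting the CH2–aryl bond of the seven-membered ring. Its aryl terminus, C4 of the central tetrahydrobenzo[1,2-b:5,4-b']difuran ring, is meta to both furan oxygens and flanked by the C3 and C5 methines, so Friedel–Crafts chemistry cannot reach it, but a bromine carried from the starting material can. The key step, an intramolecular B-alkyl Suzuki–Miyaura coupling, closes the dibenzocycloheptane in one operation without touching any stereocentre. Its precursor is a bromo boronate: the C2-symmetric 4-bromo bis(trans-diaryldihydrofuran) core, made by double asymmetric carbene C–H insertion, desymmetrised by mono-iodination and an enantioselective arylboration of 2,4-dimethoxystyrene that installs the (R)-CH(Ar)CH2Bpin arm.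

Key step: step 12

Assumption: Rh2(R-PTAD)4 is taken to give the cis-2,3 insertion products of the 3R,5R series, and the chosen enantiomer of the sulfoxide–phosphine ligand the 1R arm; if either sense proves opposite, the mirror-image catalyst or ligand is used with no other change.

Step 1
Reactants: 1 2-bromo-4,6-dimethoxybenzaldehyde
Product: 2 2-bromo-4,6-dimethoxybenzene-1,3-dicarbaldehyde
Conditions: Cl2CHOMe, TiCl4, CH2Cl2, 0 °C to rt; then H2O
Reagents that add atoms: dichloromethyl methyl ether ClC(Cl)OC; water O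
Why: Rieche formylation (electrophilic aromatic substitution) should go to C3, the only free position para to a methoxy group, the same preference that places the first formyl group next to bromine in 1.

Step 2
Reactants: 2 2-bromo-4,6-dimethoxybenzene-1,3-dicarbaldehyde
Product: 3 2-bromo-4,6-dihydroxybenzene-1,3-dicarbaldehyde
Conditions: BCl3, CH2Cl2, −10 °C to rt; then H2O
Reagents that add atoms: none
Why: Chelation-assisted Lewis-acid ether cleavage, since each methoxy group is ortho to a formyl group.

Step 3
Reactants: 3 2-bromo-4,6-dihydroxybenzene-1,3-dicarbaldehyde; 4 4-methoxybenzyl chloride (two equivalents, one per phenol)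
Product: 5 2-bromo-4,6-bis[(4-methoxyphenyl)methoxy]benzene-1,3-dicarbaldehyde
Conditions: 4 (2.3 equiv), K2CO3 (3 equiv), DMF, 60 °C
Reagents that add atoms: 4-methoxybenzyl chloride (the second equivalent of 4) COc1ccc(CCl)cc1
Why: Twofold Williamson etherification, one molecule of 4 per phenol; the benzyl groups are not protecting groups but supply C2 and C6 of the future dihydrofurans together with their 4-methoxyphenyl rings.

Step 4
Reactants: 5 2-bromo-4,6-bis[(4-methoxyphenyl)methoxy]benzene-1,3-dicarbaldehyde; 6 3,5-dimethoxyphenylmagnesium chloride (two equivalents, one per aldehyde)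
Product: 7 [2-bromo-4,6-bis[(4-methoxyphenyl)methoxy]-1,3-phenylene]bis[(3,5-dimethoxyphenyl)methanol] (diastereomer mixture)
Conditions: 6 (2.4 equiv), THF, −40 to 0 °C; aqueous NH4Cl work-up
Reagents that add atoms: 3,5-dimethoxyphenylmagnesium chloride (the second equivalent of 6) COc1cc(OC)cc([Mg]Cl)c1
Why: Twofold Grignard 1,2-addition, one molecule of 6 per aldehyde, should outrun halogen–magnesium exchange at the electron-rich aryl bromide; the carbinol centres are destroyed in step 5, so their configuration is irrelevant.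

Step 5
Reactants: 7 bis(diarylmethanol)
Product: 8 [2-bromo-4,6-bis[(4-methoxyphenyl)methoxy]-1,3-phenylene]bis[(3,5-dimethoxyphenyl)methanone]
Conditions: Dess–Martin periodinane (2.5 equiv), CH2Cl2, rt
Reagents that add atoms: none
Why: Dess–Martin oxidation of the two benzhydrols to diaryl ketones under near-neutral conditions that leave the 4-methoxybenzyl ethers intact.

Step 6
Reactants: 8 bis(diaryl ketone)
Product: 9 bis-hydrazone of 8
Conditions: N2H4 (anhydrous, excess), AcOH (cat.), n-BuOH, 110 °C
Reagents that add atoms: hydrazine NN; hydrazine (the second equivalent, for the second carbonyl group) NN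
Why: Acid-catalysed hydrazone condensation at both carbonyl groups, run under forcing conditions because each carbonyl is flanked by bromine and a benzyloxy group.

Step 7
Reactants: 9 bis-hydrazone
Product: 11 (2S,3R,5R,6S)-4-bromo-3,5-bis(3,5-dimethoxyphenyl)-2,6-bis(4-methoxyphenyl)-2,3,5,6-tetrahydrobenzo[1,2-b:5,4-b']difuran (both dihydrofurans cis), via bis-diazo compound 10 (not isolated)
Conditions: MnO2, CH2Cl2, 0 °C, filter; then Rh2(R-PTAD)4 (2 mol%), CH2Cl2, −20 °C to rt, dilute
Reagents that add atoms: none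
Why: MnO2 dehydrogenates both hydrazones to diaryldiazomethanes and the chiral dirhodium tetracarboxylate converts each into a donor/donor carbene that inserts into the adjacent benzylic O–CH2 bond (1,5 C–H insertion), the catalyst setting C3 and C5 as R and the concerted insertion giving the kinetic cis-2,3 arrangement; two insertions in one molecule should divert the minor sense into a separable meso-type diastereomer.

Step 8
Reactants: 11 cis,cis core
Product: 12 (2R,3R,5R,6R)-4-bromo-3,5-bis(3,5-dimethoxyphenyl)-2,6-bis(4-methoxyphenyl)-2,3,5,6-tetrahydrobenzo[1,2-b:5,4-b']difuran (both dihydrofurans trans; C2-symmetric)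
Conditions: CF3CO2H, CH2Cl2, 0 °C to rt
Reagents that add atoms: none
Why: Acid-mediated epimerisation by reversible ionisation of each benzylic C–O bond to a 4-methoxybenzyl cation and reclosure by the tethered phenol oxygen should equilibrate C2 and C6 to the thermodynamic trans isomers while C3 and C5 stay untouched.

Step 9
Reactants: 12 trans,trans core
Product: 13 (2R,3R,5S,6R)-4-bromo-5-(2-iodo-3,5-dimethoxyphenyl)-3-(3,5-dimethoxyphenyl)-2,6-bis(4-methoxyphenyl)-2,3,5,6-tetrahydrobenzo[1,2-b:5,4-b']difuran (geometry as in 12; the C5 descriptor changes only through the priority of iodine)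
Conditions: N-iodosuccinimide (1 equiv), CF3CO2H (cat.), MeCN/CH2Cl2, 0 °C, partial conversion
Reagents that add atoms: N-iodosuccinimide O=C1CCC(=O)N1I
Why: Electrophilic aromatic iodination at the position of a 3,5-dimethoxyphenyl ring that is para to one methoxy and ortho to the other; the C2 axis and free rotation of the aryl rings make all four such positions equivalent, so a single mono-iodide should form and unreacted 12 can be recycled.

Step 10
Reactants: 14 2,4-dimethoxybenzaldehyde
Product: 15 2,4-dimethoxystyrene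
Conditions: Ph3PCH3Br, KOtBu, THF, 0 °C to rt
Reagents that add atoms: methyltriphenylphosphonium bromide C[P+](c1ccccc1)(c1ccccc1)c1ccccc1.[Br-]
Why: Wittig methylenation of the aldehyde.

Step 11
Reactants: 13 mono-iodide; 15 2,4-dimethoxystyrene
Product: 16 (2R,3R,5R,6R)-4-bromo-5-{2-[(1R)-1-(2,4-dimethoxyphenyl)-2-(4,4,5,5-tetramethyl-1,3,2-dioxaborolan-2-yl)ethyl]-3,5-dimethoxyphenyl}-3-(3,5-dimethoxyphenyl)-2,6-bis(4-methoxyphenyl)-2,3,5,6-tetrahydrobenzo[1,2-b:5,4-b']difuran
Conditions: CuCl (10 mol%), chiral sulfoxide–phosphine ligand (12 mol%), Pd(dppf)Cl2 (5 mol%), B2pin2, NaOtBu, THF, 0 °C to rt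
Reagents that add atoms: bis(pinacolato)diboron CC1(C)OB(OC1(C)C)B1OC(C)(C)C(C)(C)O1
Why: Cooperative copper/palladium arylboration, in which enantioselective syn-borylcupration of the styrene puts boron on the terminal carbon and copper on the benzylic carbon, and stereospecific transfer to the arylpalladium iodide (oxidative addition at C–I is far faster than at the flanked C–Br) followed by reductive elimination gives the 2,2-diarylethyl boronate, the chiral ligand on copper setting the new centre as R.

Step 12
Reactants: 16 bromo boronate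
Product: 17 octa-O-methyl ether of the target (all five stereocentres as in 18)
Conditions: Pd(OAc)2 (10 mol%), RuPhos (20 mol%), KOH, THF/H2O 10:1, 70 °C, 5 mM
Reagents that add atoms: none
Why: Oxidative addition of zerovalent palladium into the C4–Br bond, hydroxide-assisted transmetalation of the primary alkyl boronate and C(sp3)–C(sp2) reductive elimination form the C4–CH2 bond. The closest known reaction type is the B-alkyl Suzuki–Miyaura coupling of primary 2,2-diarylethyl pinacol boronates with aryl bromides, here run intramolecularly. The seven-membered ring closes by reductive elimination from an eight-membered palladacycle, the only ring size the tether allows because the boronate arm sits on the aryl ring attached to C5, next to C4. No stereocentre is formed: the R centre of the arm is beta to boron and is carried through unchanged, and the four dihydrofuran centres are inert to aqueous KOH at 70 °C. The step needs oxidative addition at a doubly flanked bromide and reductive elimination faster than beta-hydride elimination or protodeboronation, which the bulky electron-rich RuPhos ligand and the tied-back five-membered rings beside C4 should secure, while high dilution suppresses intermolecular coupling.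

Step 13
Reactants: 17 octamethyl ether
Product: 18 target CNP0154047.1
Conditions: BBr3 (excess), CH2Cl2, −78 °C to rt; then MeOH/H2O
Reagents that add atoms: none
Why: Lewis-acid cleavage of all eight aryl methyl ethers; the trans dihydrofurans are the thermodynamic isomers, so any reversible opening of the benzylic C–O bonds under BBr3 should return the same configuration.

Compound list

1 | 2-bromo-4,6-dimethoxybenzaldehyde | COc1cc(OC)c(C=O)c(Br)c1 | starting material
2 | 2-bromo-4,6-dimethoxybenzene-1,3-dicarbaldehyde | COc1cc(OC)c(C=O)c(Br)c1C=O | intermediate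
3 | 2-bromo-4,6-dihydroxybenzene-1,3-dicarbaldehyde | Oc1cc(O)c(C=O)c(Br)c1C=O | intermediate
4 | 4-methoxybenzyl chloride | COc1ccc(CCl)cc1 | starting material
5 | 2-bromo-4,6-bis[(4-methoxyphenyl)methoxy]benzene-1,3-dicarbaldehyde | COc1ccc(COc2cc(OCc3ccc(OC)cc3)c(C=O)c(Br)c2C=O)cc1 | intermediate
6 | 3,5-dimethoxyphenylmagnesium chloride (THF solution) | COc1cc(OC)cc([Mg]Cl)c1 | starting material
7 | [2-bromo-4,6-bis[(4-methoxyphenyl)methoxy]-1,3-phenylene]bis[(3,5-dimethoxyphenyl)methanol], diastereomer mixture | COc1ccc(COc2cc(OCc3ccc(OC)cc3)c(C(O)c3cc(OC)cc(OC)c3)c(Br)c2C(O)c2cc(OC)cc(OC)c2)cc1 | intermediate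
8 | [2-bromo-4,6-bis[(4-methoxyphenyl)methoxy]-1,3-phenylene]bis[(3,5-dimethoxyphenyl)methanone] | COc1ccc(COc2cc(OCc3ccc(OC)cc3)c(C(=O)c3cc(OC)cc(OC)c3)c(Br)c2C(=O)c2cc(OC)cc(OC)c2)cc1 | intermediate
9 | bis-hydrazone of 8 | COc1ccc(COc2cc(OCc3ccc(OC)cc3)c(C(=NN)c3cc(OC)cc(OC)c3)c(Br)c2C(=NN)c2cc(OC)cc(OC)c2)cc1 | intermediate
10 | 3-bromo-2,4-bis[diazo(3,5-dimethoxyphenyl)methyl]-1,5-bis[(4-methoxyphenyl)methoxy]benzene | COc1ccc(COc2cc(OCc3ccc(OC)cc3)c(C(=[N+]=[N-])c3cc(OC)cc(OC)c3)c(Br)c2C(=[N+]=[N-])c2cc(OC)cc(OC)c2)cc1 | intermediate (not isolated)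
11 | (2S,3R,5R,6S)-4-bromo-3,5-bis(3,5-dimethoxyphenyl)-2,6-bis(4-methoxyphenyl)-2,3,5,6-tetrahydrobenzo[1,2-b:5,4-b']difuran, both dihydrofurans cis | COc1ccc(cc1)[C@H]1Oc2cc3O[C@H](c4ccc(OC)cc4)[C@H](c4cc(OC)cc(OC)c4)c3c(Br)c2[C@H]1c1cc(OC)cc(OC)c1 | intermediate
12 | (2R,3R,5R,6R)-4-bromo-3,5-bis(3,5-dimethoxyphenyl)-2,6-bis(4-methoxyphenyl)-2,3,5,6-tetrahydrobenzo[1,2-b:5,4-b']difuran, both dihydrofurans trans | COc1ccc(cc1)[C@@H]1Oc2cc3O[C@@H](c4ccc(OC)cc4)[C@H](c4cc(OC)cc(OC)c4)c3c(Br)c2[C@H]1c1cc(OC)cc(OC)c1 | intermediate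
13 | (2R,3R,5S,6R)-4-bromo-5-(2-iodo-3,5-dimethoxyphenyl)-3-(3,5-dimethoxyphenyl)-2,6-bis(4-methoxyphenyl)-2,3,5,6-tetrahydrobenzo[1,2-b:5,4-b']difuran, geometry as in 12 | COc1ccc(cc1)[C@@H]1Oc2cc3O[C@@H](c4ccc(OC)cc4)[C@H](c4c(I)c(OC)cc(OC)c4)c3c(Br)c2[C@H]1c1cc(OC)cc(OC)c1 | intermediate
14 | 2,4-dimethoxybenzaldehyde | COc1ccc(C=O)c(OC)c1 | starting material
15 | 2,4-dimethoxystyrene | COc1ccc(C=C)c(OC)c1 | intermediate
16 | (2R,3R,5R,6R)-4-bromo-5-{2-[(1R)-1-(2,4-dimethoxyphenyl)-2-(4,4,5,5-tetramethyl-1,3,2-dioxaborolan-2-yl)ethyl]-3,5-dimethoxyphenyl}-3-(3,5-dimethoxyphenyl)-2,6-bis(4-methoxyphenyl)-2,3,5,6-tetrahydrobenzo[1,2-b:5,4-b']difuran | COc1ccc(cc1)[C@@H]1Oc2cc3O[C@@H](c4ccc(OC)cc4)[C@H](c4c([C@H](CB5OC(C)(C)C(C)(C)O5)c5ccc(OC)cc5OC)c(OC)cc(OC)c4)c3c(Br)c2[C@H]1c1cc(OC)cc(OC)c1 | intermediate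
17 | octa-O-methyl ether of the target: core of 12 in which C4 and position 2 of the dimethoxyphenyl ring on C5 are bridged by CH2–CH(2,4-dimethoxyphenyl), bridge methine R, seven-membered ring | COc1ccc([C@@H]2Oc3cc4c5c(c3[C@H]2c2cc(OC)cc(OC)c2)C[C@H](c2ccc(OC)cc2OC)c2c(OC)cc(OC)cc2[C@H]5[C@H](c2ccc(OC)cc2)O4)cc1 | intermediate
18 | CNP0154047.1: (2R,3R,5R,6R)-2,6-bis(4-hydroxyphenyl)-3-(3,5-dihydroxyphenyl)-tetrahydrobenzo[1,2-b:5,4-b']difuran whose C4 and position 2 of the 3,5-dihydroxyphenyl ring on C5 are bridged by CH2–CH(2,4-dihydroxyphenyl), bridge methine R, both dihydrofurans trans | Oc1ccc([C@@H]2Oc3cc4c5c(c3[C@H]2c2cc(O)cc(O)c2)C[C@H](c2ccc(O)cc2O)c2c(O)cc(O)cc2[C@H]5[C@H](c2ccc(O)cc2)O4)cc1 | target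

Total step count: 13. Longest linear sequence: 12 (steps 1–9 and 11–13; step 10 is a side branch).

Steps most likely to fail

Step 12. Ring closure may be lost to beta-hydride elimination or protodeboronation if oxidative addition at the doubly flanked C4–Br bond is slow. The fallback changes the organometallic from boron to zinc and sets out from 16. Oxidation with NaBO3 in THF/H2O gives the primary alcohol F1, and the Appel reaction (I2, PPh3, imidazole) turns it into the primary iodide F2. Zinc insertion (Zn dust, LiCl, THF) gives the alkylzinc iodide F3, which is used in situ for an intramolecular Negishi coupling at C4–Br (Pd(OAc)2, CPhos, THF/toluene). This returns to the route at 17.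

Step 11. Transfer of the benzylic copper intermediate to the congested arylpalladium may be too slow, so that the styrene is merely protoborated or the arm forms with poor enantiocontrol. The fallback builds the arm in two separate bond-forming events from 13. 2',4'-Dimethoxyacetophenone is condensed with p-toluenesulfonohydrazide (MeOH, 60 °C) to give the N-tosylhydrazone F4. A Barluenga coupling of 13 with it (Pd2(dba)3, XPhos, LiOtBu, dioxane, 90 °C) gives the 1,1-diarylethylene F5. A copper-catalysed enantioselective hydroboration of its terminal alkene (CuCl, chiral bisphosphine, NaOtBu, HBpin), with boron going to the terminal carbon, then returns to the route at 16.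

Step 6. Condensation may stall at carbonyl groups shielded by bromine and a benzyloxy group. The fallback reaches the diazo groups through silyl hydrazones and sets out from 8. Treatment with 1,2-bis(tert-butyldimethylsilyl)hydrazine and catalytic Sc(OTf)3 gives the bis(N-silylhydrazone) F6. Oxidation with (difluoroiodo)benzene and 2-chloropyridine then gives the bis-diazo compound 10, where the rhodium stage of step 7 takes over.

Further compounds

F1 | step 12 | primary alcohol: 16 with CH2OH in place of CH2Bpin, configuration unchanged | COc1ccc(cc1)[C@@H]1Oc2cc3O[C@@H](c4ccc(OC)cc4)[C@H](c4c([C@H](CO)c5ccc(OC)cc5OC)c(OC)cc(OC)c4)c3c(Br)c2[C@H]1c1cc(OC)cc(OC)c1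
F2 | step 12 | primary iodide: 16 with CH2I in place of CH2Bpin, configuration unchanged | COc1ccc(cc1)[C@@H]1Oc2cc3O[C@@H](c4ccc(OC)cc4)[C@H](c4c([C@H](CI)c5ccc(OC)cc5OC)c(OC)cc(OC)c4)c3c(Br)c2[C@H]1c1cc(OC)cc(OC)c1
F3 | step 12 | alkylzinc iodide: 16 with CH2ZnI in place of CH2Bpin, not isolated | COc1ccc(cc1)[C@@H]1Oc2cc3O[C@@H](c4ccc(OC)cc4)[C@H](c4c([C@H](C[Zn]I)c5ccc(OC)cc5OC)c(OC)cc(OC)c4)c3c(Br)c2[C@H]1c1cc(OC)cc(OC)c1
F4 | step 11 | N-tosylhydrazone of 2',4'-dimethoxyacetophenone | COc1ccc(C(C)=NNS(=O)(=O)c2ccc(C)cc2)c(OC)c1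
F5 | step 11 | 1,1-diarylethylene: 13 with a 1-(2,4-dimethoxyphenyl)vinyl group in place of iodine | COc1ccc(cc1)[C@@H]1Oc2cc3O[C@@H](c4ccc(OC)cc4)[C@H](c4c(C(=C)c5ccc(OC)cc5OC)c(OC)cc(OC)c4)c3c(Br)c2[C@H]1c1cc(OC)cc(OC)c1
F6 | step 6 | bis(N-tert-butyldimethylsilylhydrazone) of 8 | COc1ccc(COc2cc(OCc3ccc(OC)cc3)c(C(=NN[Si](C)(C)C(C)(C)C)c3cc(OC)cc(OC)c3)c(Br)c2C(=NN[Si](C)(C)C(C)(C)C)c2cc(OC)cc(OC)c2)cc1
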